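**Plan**
Retrosynthesis: the O9 senecioate and O8 tiglate C–O bonds are cut first, then the C7–isopropenyl bond (epoxide opening), then the C9–C10 ring-fusion bond (intramolecular Stetter), then C8–C9 (hydroformylation) and the C5–C6 and C5–C14 bonds (enolate alkylations).
Enabling feature (eremophilane numbering; ring A = C1–C5 and C10, ring B = C5–C10): the C9 oxygen and the C2 ketone are 1,4-related through C10 and C1, a dissonant pairing, so C9 must react as an acyl anion toward C10 of a C1=C10–C2=O enone.
Forward: ring A comes from (S)-pulegone as (S)-5-methylcyclohexenone; C5 is methylated and allylated, the enone is transposed, the allyl group is homologated to the C9 aldehyde, and ring B closes in the carbene-catalysed step to the cis-decalin-2,9-dione.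
Ring B is then desaturated at C7–C8, reduced at C9, epoxidised under hydroxyl direction, opened at C7 by an isopropenyl copper reagent and acylated at O8, then O9, before the C2 ketal is removed.
Stereochemistry: C4 from pulegone; C5 by allylation anti to C15; C10 by the tether (cis fusion); C9 by convex-face hydride addition; C8 and C7 by syn-directed epoxidation and anti opening.

Key step: step 10

Remark: bicyclic compounds carry eremophilane numbering (C14 = methyl on C5, C15 = methyl on C4), β is the face of C14 and H10, α the opposite face; (S)-pulegone, tigloyl chloride and 3-methylbut-2-enoyl chloride are taken as commercial.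

**Route**

Step 1
Reactants: 1 (S)-pulegone
Product: 2 (6S)-2,2,6-trimethyl-1-oxaspiro[2.5]octan-4-one (pulegone oxide, both spiro epimers)
Conditions: 30% H2O2, LiOH·H2O (cat.), MeOH, 0 °C to rt
Reagents that add atoms: hydrogen peroxide, OO
Why: Weitz–Scheffer nucleophilic epoxidation of the tetrasubstituted enone; the spiro epimers are immaterial because that carbon loses its oxygen in step 2, and the methyl-bearing centre is untouched.

Step 2
Reactants: 2 pulegone oxide
Product: 3 (5S)-5-methyl-2-(phenylsulfanyl)cyclohexan-1-one (C2 epimers)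
Conditions: PhSH (1.2 equiv), NaSPh (0.2 equiv), THF, reflux
Reagents that add atoms: benzenethiol, Sc1ccccc1
Why: Thiolate opens the epoxide at the ring α-carbon and the resulting β-alkoxy ketone undergoes retro-aldol loss of acetone, after which the thiol protonates the enolate and regenerates thiolate; the C2 epimer mixture is immaterial.

Step 3
Reactants: 3 (5S)-5-methyl-2-(phenylsulfanyl)cyclohexan-1-one
Product: 5 (5S)-5-methylcyclohex-2-en-1-one, via sulfoxide 4 (not isolated)
Conditions: 3-chloroperoxybenzoic acid (mCPBA, 1.0 equiv), CH2Cl2, −78 °C; NaHCO3 wash; then toluene, 110 °C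
Reagents that add atoms: none
Why: Sulfide oxidation followed by thermal sulfoxide syn-elimination, which can only take a hydrogen from C3, should give the conjugated enone with the remote methyl stereocentre intact.

Step 4
Reactants: 5 (5S)-5-methylcyclohex-2-en-1-one
Product: 7 (5S)-5,6-dimethylcyclohex-2-en-1-one (C6 epimers), via lithium dienolate 6 (not isolated)
Conditions: LiN(iPr)2, THF, −78 °C; MeI, −78 to 0 °C
Reagents that add atoms: iodomethane, CI
Why: Kinetic α′-deprotonation of the cyclohexenone gives the cross-conjugated dienolate, which is C-methylated (enolate alkylation); either C6 epimer serves because this centre is enolised again in step 5.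

Step 5
Reactants: 7 (5S)-5,6-dimethylcyclohex-2-en-1-one; 8 allyl bromide
Product: 10 (5S,6R)-5,6-dimethyl-6-(prop-2-en-1-yl)cyclohex-2-en-1-one, via lithium dienolate 9 (not isolated)
Conditions: LiN(iPr)2, THF, −78 °C; 8, DMPU, −78 °C to rt
Reagents that add atoms: allyl bromide 8, C=CCBr
Why: Second α′-enolate alkylation; in the planar tetrasubstituted enolate the C5 methyl turns pseudoaxial to avoid allylic strain with the C6 methyl and allyl bromide adds to the opposite face, so the allyl group ends trans to the secondary methyl and the two methyls cis, as in alkylations of 2,3-dimethylcyclohexanone enolates.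

Step 6
Reactants: 10 (5S,6R)-5,6-dimethyl-6-(prop-2-en-1-yl)cyclohex-2-en-1-one
Product: 11 (3R,4S)-3,4-dimethyl-3-(prop-2-en-1-yl)-7-oxabicyclo[4.1.0]heptan-2-one (epoxide epimers)
Conditions: 30% H2O2, NaOH (cat.), MeOH, 0 °C
Reagents that add atoms: hydrogen peroxide, OO
Why: Weitz–Scheffer epoxidation attacks only the electron-poor enone double bond and leaves the allyl group alone; the epoxide configuration is irrelevant because both carbons lose it in steps 7 and 8.

Step 7
Reactants: 11 epoxy ketone
Product: 12 (4R,5S)-4,5-dimethyl-4-(prop-2-en-1-yl)cyclohex-2-en-1-ol (C1 epimers)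
Conditions: N2H4·H2O, AcOH (cat.), MeOH, 0 °C to rt, under N2
Reagents that add atoms: none
Why: Wharton rearrangement: the epoxy hydrazone opens to an alkenyl diazene that loses dinitrogen, moving the oxygen to the former β-carbon and the double bond next to the quaternary carbon; the carbinol epimers converge in step 8.

Step 8
Reactants: 12 allylic alcohol
Product: 13 (4R,5S)-4,5-dimethyl-4-(prop-2-en-1-yl)cyclohex-2-en-1-one
Conditions: MnO2, CH2Cl2, rt
Reagents that add atoms: none
Why: Allylic alcohol oxidation by MnO2 completes the 1,3-carbonyl transposition without affecting the terminal alkene or the two stereocentres.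

Step 9
Reactants: 13 (4R,5S)-4,5-dimethyl-4-(prop-2-en-1-yl)cyclohex-2-en-1-one
Product: 14 4-[(1R,6S)-1,6-dimethyl-4-oxocyclohex-2-en-1-yl]butanal
Conditions: Rh(CO)2(acac) (1 mol %), 4,5-bis(diphenylphosphino)-9,9-dimethylxanthene (2 mol %), CO/H2 (1:1, 10 bar), toluene, 70 °C
Reagents that add atoms: carbon monoxide, [C-]#[O+]
Why: Rhodium-catalysed hydroformylation with a wide-bite-angle diphosphine places the formyl group on the terminal carbon of the monosubstituted alkene (linear selectivity reinforced by the neighbouring quaternary carbon), while the disubstituted conjugated alkene should not insert under these mild conditions.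

Step 10
Reactants: 14 4-[(1R,6S)-1,6-dimethyl-4-oxocyclohex-2-en-1-yl]butanal
Product: 15 (4S,5R,10S)-4,5-dimethyl-cis-decalin-2,9-dione [(4S,4aR,8aS)-4,4a-dimethyloctahydronaphthalene-2,8(1H,3H)-dione]
Conditions: 2-(pentafluorophenyl)-6,7-dihydro-5H-pyrrolo[2,1-c][1,2,4]triazol-2-ium tetrafluoroborate (20 mol %), KN(SiMe3)2 (20 mol %), toluene, 23 °C
Reagents that add atoms: none
Why: The triazolylidene adds to the C9 aldehyde and proton transfer gives the Breslow intermediate, whose nucleophilic C9 adds to C10 of the C1=C10–C2=O enone; protonation of the C1–C2 enolate and loss of the carbene release the C9 ketone. The closest known reaction type is the carbene-catalysed intramolecular Stetter reaction of aliphatic aldehydes tethered to 4,4-disubstituted cyclohexenones and cyclohexadienones. Ring B closes in a 6-exo-trig mode. C10 is the one new stereocentre and is controlled by the tether: with perpendicular approach to the enone, the chain anchored at C5 can reach C10 only with the new C9–C10 bond gauche to C5–C6, so C9 arrives on the face of C6 and H10 ends cis to C14. The step needs 1,4-addition to win over benzoin coupling, aldol addition and enolisation of the aldehyde; intramolecularity, the gem-disubstituted C5, the unsubstituted acceptor carbon and the weakly basic N-pentafluorophenyl carbene secure this. Only catalytic base is present, so the new centre α to the C9 ketone should not epimerise.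

Step 11
Reactants: 15 cis-decalin-2,9-dione
Product: 16 (4S,5R,10S)-2,2-(ethylenedioxy)-4,5-dimethyl-cis-decalin-9-one
Conditions: Me3SiOCH2CH2OSiMe3 (1.1 equiv), Me3SiOSO2CF3 (5 mol %), CH2Cl2, −78 °C
Reagents that add atoms: 1,2-bis(trimethylsilyloxy)ethane, C[Si](C)(C)OCCO[Si](C)(C)C
Why: Noyori ketalisation under kinetic control should pick the C2 ketone, which lies between two methylenes, over the C9 ketone flanked by the ring-fusion methine and quaternary C5; the aprotic, low-temperature conditions avoid enolisation toward C10 and keep the cis fusion.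

Step 12
Reactants: 16 keto ketal
Product: 18 (4S,5R,10S)-2,2-(ethylenedioxy)-4,5-dimethyl-cis-decal-7-en-9-one, via lithium enolate 17 (not isolated)
Conditions: LiN(iPr)2 (1.1 equiv), THF, −78 °C; then PhS(Cl)=NtBu (1.2 equiv), −78 °C
Reagents that add atoms: none
Why: Kinetic deprotonation occurs at the C8 methylene and not at the hindered C10 methine, and the enolate is dehydrogenated in the same flask by the Mukaiyama sulfinimidoyl chloride (sulfenylation at C8, then intramolecular elimination of the sulfenamide), giving the C7=C8 enone without touching C10.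

Step 13
Reactants: 18 enone ketal
Product: 19 (4S,5R,9R,10S)-2,2-(ethylenedioxy)-4,5-dimethyl-cis-decal-7-en-9-ol (9α-hydroxyl)
Conditions: NaBH4, CeCl3·7H2O, MeOH, −78 °C
Reagents that add atoms: none
Why: Luche 1,2-reduction; hydride should reach C9 from the convex β face, because the α face is covered by ring A (axial C4 and the axial ketal oxygen), which places the hydroxyl α.

Step 14
Reactants: 19 allylic alcohol
Product: 20 (4S,5R,7R,8S,9S,10S)-7α,8α-epoxy-2,2-(ethylenedioxy)-4,5-dimethyl-cis-decalin-9α-ol
Conditions: VO(acac)2 (5 mol %), tBuOOH, CH2Cl2, 0 °C to rt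
Reagents that add atoms: tert-butyl hydroperoxide, CC(C)(C)OO
Why: Vanadium-catalysed hydroxyl-directed epoxidation delivers the peroxide oxygen from the alkoxide-bound metal to the alkene face syn to the 9α-hydroxyl, which fixes C7 and C8 as the α-epoxide.

Step 15
Reactants: 20 epoxy alcohol; 21 isopropenylmagnesium bromide
Product: 22 (4S,5R,7R,8R,9S,10S)-2,2-(ethylenedioxy)-10βH-eremophil-11-ene-8α,9α-diol
Conditions: 21 (4 equiv), CuI (20 mol %), THF, −30 to 0 °C; aq NH4Cl
Reagents that add atoms: isopropenylmagnesium bromide 21, C=C(C)[Mg]Br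
Why: Copper-catalysed Grignard opening of the epoxide is an SN2 process: the isopropenyl group should enter at C7, the epoxide carbon remote from the C9 alkoxide (the usual course for cis-2,3-epoxycyclohexanols), from the β face with inversion, which sets C7 and leaves the C8 oxygen α.

Step 16
Reactants: 22 diol; 23 tigloyl chloride [(2E)-2-methylbut-2-enoyl chloride]
Product: 24 (4S,5R,7R,8R,9S,10S)-2,2-(ethylenedioxy)-9α-hydroxy-10βH-eremophil-11-en-8α-yl (2E)-2-methylbut-2-enoate
Conditions: 23 (1.1 equiv), pyridine, 4-(dimethylamino)pyridine (DMAP, cat.), CH2Cl2, −20 to 0 °C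
Reagents that add atoms: tigloyl chloride 23, C/C=C(\C)C(Cl)=O
Why: DMAP-catalysed acylation with a limiting amount of acid chloride should select the equatorial C8 hydroxyl over the axial C9 hydroxyl, which sits on the concave face next to the ring fusion.

Step 17
Reactants: 24 mono-tiglate; 25 3-methylbut-2-enoyl chloride
Product: 26 (4S,5R,7R,8R,9S,10S)-2,2-(ethylenedioxy)-9α-(3-methylbut-2-enoyloxy)-10βH-eremophil-11-en-8α-yl (2E)-2-methylbut-2-enoate
Conditions: 25 (3 equiv), pyridine, DMAP, CH2Cl2, 0 °C to rt
Reagents that add atoms: 3-methylbut-2-enoyl chloride 25, CC(C)=CC(Cl)=O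
Why: DMAP-catalysed acylation of the remaining hindered secondary alcohol with excess acid chloride; pyridine is used in place of a trialkylamine so that the acid chloride is not turned into a vinylketene and the double bond stays conjugated.

Step 18
Reactants: 26 ketal diester
Product: 27 CNP0181050.1, (4S,5R,7R,8R,9S,10S)-8α-[(2E)-2-methylbut-2-enoyloxy]-9α-(3-methylbut-2-enoyloxy)-10βH-eremophil-11-en-2-one
Conditions: pyridinium 4-toluenesulfonate, acetone/H2O (10:1), 50 °C
Reagents that add atoms: water, O
Why: Mild acid-catalysed hydrolysis of the dioxolane frees the C2 ketone without touching the two enoates, the isopropenyl group or any stereocentre (none is α to C2).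

**Compound list**
1 | (S)-pulegone | C[C@H]1CCC(=C(C)C)C(=O)C1 | starting material
2 | (6S)-2,2,6-trimethyl-1-oxaspiro[2.5]octan-4-one (spiro epimers) | C[C@H]1CCC2(OC2(C)C)C(=O)C1 | intermediate
3 | (5S)-5-methyl-2-(phenylsulfanyl)cyclohexan-1-one (C2 epimers) | C[C@H]1CCC(Sc2ccccc2)C(=O)C1 | intermediate
4 | (5S)-5-methyl-2-(phenylsulfinyl)cyclohexan-1-one (not isolated) | C[C@H]1CCC(S(=O)c2ccccc2)C(=O)C1 | intermediate
5 | (5S)-5-methylcyclohex-2-en-1-one | C[C@H]1CC=CC(=O)C1 | intermediate
6 | lithium (3S)-3-methylcyclohexa-1,5-dien-1-olate (not isolated) | C[C@H]1CC=CC(O[Li])=C1 | intermediate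
7 | (5S)-5,6-dimethylcyclohex-2-en-1-one (C6 epimers) | C[C@H]1CC=CC(=O)C1C | intermediate
8 | allyl bromide | C=CCBr | starting material
9 | lithium (3S)-2,3-dimethylcyclohexa-1,5-dien-1-olate (not isolated) | C[C@H]1CC=CC(O[Li])=C1C | intermediate
10 | (5S,6R)-5,6-dimethyl-6-(prop-2-en-1-yl)cyclohex-2-en-1-one | C=CC[C@@]1(C)C(=O)C=CC[C@@H]1C | intermediate
11 | (3R,4S)-3,4-dimethyl-3-(prop-2-en-1-yl)-7-oxabicyclo[4.1.0]heptan-2-one (epoxide epimers) | C=CC[C@@]1(C)C(=O)C2OC2C[C@@H]1C | intermediate
12 | (4R,5S)-4,5-dimethyl-4-(prop-2-en-1-yl)cyclohex-2-en-1-ol (C1 epimers) | C=CC[C@@]1(C)C=CC(O)C[C@@H]1C | intermediate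
13 | (4R,5S)-4,5-dimethyl-4-(prop-2-en-1-yl)cyclohex-2-en-1-one | C=CC[C@@]1(C)C=CC(=O)C[C@@H]1C | intermediate
14 | 4-[(1R,6S)-1,6-dimethyl-4-oxocyclohex-2-en-1-yl]butanal | O=CCCC[C@@]1(C)C=CC(=O)C[C@@H]1C | intermediate
15 | (4S,5R,10S)-4,5-dimethyl-cis-decalin-2,9-dione | O=C1CCC[C@@]2(C)[C@@H]1CC(=O)C[C@@H]2C | intermediate
16 | (4S,5R,10S)-2,2-(ethylenedioxy)-4,5-dimethyl-cis-decalin-9-one | O=C1CCC[C@@]2(C)[C@@H]1CC3(OCCO3)C[C@@H]2C | intermediate
17 | lithium C8=C9 enolate of 16 (not isolated) | [Li]OC1=CCC[C@@]2(C)[C@@H]1CC3(OCCO3)C[C@@H]2C | intermediate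
18 | (4S,5R,10S)-2,2-(ethylenedioxy)-4,5-dimethyl-cis-decal-7-en-9-one | O=C1C=CC[C@@]2(C)[C@@H]1CC3(OCCO3)C[C@@H]2C | intermediate
19 | (4S,5R,9R,10S)-2,2-(ethylenedioxy)-4,5-dimethyl-cis-decal-7-en-9-ol | O[C@@H]1C=CC[C@@]2(C)[C@@H]1CC3(OCCO3)C[C@@H]2C | intermediate
20 | (4S,5R,7R,8S,9S,10S)-7α,8α-epoxy-2,2-(ethylenedioxy)-4,5-dimethyl-cis-decalin-9α-ol | O[C@@H]1[C@@H]3O[C@@H]3C[C@@]2(C)[C@@H]1CC4(OCCO4)C[C@@H]2C | intermediate
21 | isopropenylmagnesium bromide | C=C(C)[Mg]Br | starting material
22 | (4S,5R,7R,8R,9S,10S)-2,2-(ethylenedioxy)-10βH-eremophil-11-ene-8α,9α-diol | C=C(C)[C@H]1C[C@@]2(C)[C@H](CC3(OCCO3)C[C@@H]2C)[C@H](O)[C@@H]1O | intermediate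
23 | tigloyl chloride | C/C=C(\C)C(Cl)=O | starting material
24 | 2,2-(ethylenedioxy)-9α-hydroxy-10βH-eremophil-11-en-8α-yl (2E)-2-methylbut-2-enoate | C=C(C)[C@H]1C[C@@]2(C)[C@H](CC3(OCCO3)C[C@@H]2C)[C@H](O)[C@@H]1OC(=O)/C(C)=C/C | intermediate
25 | 3-methylbut-2-enoyl chloride | CC(C)=CC(Cl)=O | starting material
26 | 2,2-(ethylenedioxy)-9α-(3-methylbut-2-enoyloxy)-10βH-eremophil-11-en-8α-yl (2E)-2-methylbut-2-enoate | C=C(C)[C@H]1C[C@@]2(C)[C@H](CC3(OCCO3)C[C@@H]2C)[C@H](OC(=O)C=C(C)C)[C@@H]1OC(=O)/C(C)=C/C | intermediate
27 | CNP0181050.1 | C=C(C)[C@H]1C[C@@]2(C)[C@H](CC(=O)C[C@@H]2C)[C@H](OC(=O)C=C(C)C)[C@@H]1OC(=O)/C(C)=C/C | target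

**Totals**
Total steps: 18. Longest linear sequence: 18 steps, from (S)-pulegone 1.

**Steps most likely to fail**

Step 10. The carbene may be diverted: the enolisable aldehyde can undergo aldol addition or benzoin coupling faster than the six-membered closure onto an acceptor carbon that sits next to quaternary C5, so that ring B forms slowly or not at all. Fallback, from 14 back to 15: the same C9–C10 bond is made reductively. SmI2 in THF/MeOH at −78 °C should bring about ketyl–olefin 6-exo cyclisation of the aldehyde onto C10 of the enone, cis-fused for the same geometric reason, to give (4S,5R,10S)-9-hydroxy-4,5-dimethyl-cis-decalin-2-one F1 as C9 epimers. Oxidation of this alcohol with Dess–Martin periodinane would then give dione 15.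

Step 15. The ring opening may take the wrong regiochemical course: the chair-like pathway for attack at C7 places the incoming group syn-axial to C14, so the nucleophile may add at C8 or react sluggishly.

Step 16. The acylation may fail to discriminate between the two hydroxyls, or the tigloyl group may migrate from O8 to O9 under the basic conditions, giving regioisomeric and doubly acylated material. Fallback, from 20 back to 24: O9 is masked before O8 exists. Silylation of 20 (Et3SiCl, imidazole) would give 7α,8α-epoxy-2,2-(ethylenedioxy)-9α-(triethylsilyloxy)-4,5-dimethyl-cis-decalin F2. Opening with 21 and CuI as in step 15 would give 2,2-(ethylenedioxy)-9α-(triethylsilyloxy)-10βH-eremophil-11-en-8α-ol F3, whose single free hydroxyl is acylated with 23 to give 2,2-(ethylenedioxy)-9α-(triethylsilyloxy)-10βH-eremophil-11-en-8α-yl (2E)-2-methylbut-2-enoate F4. HF·pyridine in THF then removes the silyl group without an alkoxide that could trigger migration, returning to 24.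

**Further compounds**
F1 | step 10 | (4S,5R,10S)-9-hydroxy-4,5-dimethyl-cis-decalin-2-one (C9 epimers) | OC1CCC[C@@]2(C)[C@@H]1CC(=O)C[C@@H]2C
F2 | step 16 | 7α,8α-epoxy-2,2-(ethylenedioxy)-9α-(triethylsilyloxy)-4,5-dimethyl-cis-decalin | CC[Si](CC)(CC)O[C@@H]1[C@@H]3O[C@@H]3C[C@@]2(C)[C@@H]1CC4(OCCO4)C[C@@H]2C
F3 | step 16 | 2,2-(ethylenedioxy)-9α-(triethylsilyloxy)-10βH-eremophil-11-en-8α-ol | C=C(C)[C@H]1C[C@@]2(C)[C@H](CC3(OCCO3)C[C@@H]2C)[C@H](O[Si](CC)(CC)CC)[C@@H]1O
F4 | step 16 | 2,2-(ethylenedioxy)-9α-(triethylsilyloxy)-10βH-eremophil-11-en-8α-yl (2E)-2-methylbut-2-enoate | C=C(C)[C@H]1C[C@@]2(C)[C@H](CC3(OCCO3)C[C@@H]2C)[C@H](O[Si](CC)(CC)CC)[C@@H]1OC(=O)/C(C)=C/C
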